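**Plan**

Numbering: ring C1 (OMe), C2 (=CH), C3 (=C, carries C7H2OBz), C4 (OH), C5 (OBz), C6 (OH).
Enabling feature: in the cyclohexene, C4(OH)–C3(=C2H)–C7 is an α-(hydroxyalkyl)acryloyl unit once C7 is an acyl carbon (Morita–Baylis–Hillman retron). C1/C6/C5 (cis, then trans) are C2/C3/C4 of D-lyxose, whose C1 and C5 become C2 and C4.
Cuts, in retrosynthetic order: the O–COPh bonds at O5 and O7, the ring bond C3–C4, C2=C3 (Wittig, brings in C3 and C7), and O–CH3 at C1.
Forward: pyranoside, then a temporary 1,4-dioxane (butane-2,3-diacetal) on O3/O4 that leaves only O2 for methylation, then lactol, open-chain thioenoate and aldehyde. The cyclohexene is then closed (the only carbocycle and the last ring formed), followed by reduction, acetal removal and two benzoylations.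
Stereochemistry: C1, C6 and C5 are carried unchanged from D-lyxose. C4 is set in the ring closure under control of the trans-fused dioxane chair, and this helper ring leaves in step 11.

Key step: step 8

**Route**

Step 1
Reactants: 1 D-lyxose
Product: 2 benzyl α-D-lyxopyranoside
Conditions: BnOH, HCl (cat.), 50 °C
Reagents that add atoms: benzyl alcohol OCc1ccccc1
Why: Fischer glycosidation under thermodynamic control should give the α-pyranoside with an axial anomeric benzyloxy group (anomeric effect), which masks C1 in a form removable by hydrogenolysis.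

Step 2
Reactants: 2 benzyl α-D-lyxopyranoside
Product: 3 benzyl 3,4-O-[(2S,3S)-2,3-dimethoxybutane-2,3-diyl]-α-D-lyxopyranoside
Conditions: butane-2,3-dione, HC(OMe)3, CSA (cat.), MeOH, reflux
Reagents that add atoms: butane-2,3-dione CC(=O)C(C)=O; methanol CO
Why: Acid-catalysed butane-2,3-diacetal formation should select the trans-diequatorial O3/O4 pair over the cis O2/O3 pair, because only the former gives a chair 1,4-dioxane with both new methoxy groups axial (anomeric control, fixing both acetal centres as S), so that O2 stays the only free hydroxyl.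

Step 3
Reactants: 3 benzyl 3,4-O-[(2S,3S)-2,3-dimethoxybutane-2,3-diyl]-α-D-lyxopyranoside
Product: 4 benzyl 3,4-O-[(2S,3S)-2,3-dimethoxybutane-2,3-diyl]-2-O-methyl-α-D-lyxopyranoside
Conditions: NaH, MeI, DMF, 0 °C to rt
Reagents that add atoms: iodomethane CI
Why: Williamson etherification of the single free hydroxyl installs the methyl ether that becomes the C1 methoxy group without touching a stereocentre.

Step 4
Reactants: 4 benzyl 3,4-O-[(2S,3S)-2,3-dimethoxybutane-2,3-diyl]-2-O-methyl-α-D-lyxopyranoside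
Product: 5 3,4-O-[(2S,3S)-2,3-dimethoxybutane-2,3-diyl]-2-O-methyl-D-lyxopyranose (lactol, both anomers)
Conditions: H2 (1 atm), Pd/C, EtOAc–EtOH, rt
Reagents that add atoms: none
Why: Catalytic hydrogenolysis of the anomeric benzyl ether should free the lactol while the acetal and the methyl ether are inert.

Step 5
Reactants: 6 methyltriphenylphosphonium bromide; 7 S-ethyl carbonochloridothioate (S-ethyl chlorothioformate)
Product: 9 S-ethyl 2-(triphenyl-λ5-phosphanylidene)ethanethioate, via methylenetriphenylphosphorane 8 (not isolated)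
Conditions: 6 (2 equiv), NaHMDS (2 equiv), THF, 0 °C; then 7 (1 equiv), −78 °C to rt
Reagents that add atoms: none
Why: C-acylation of a non-stabilised ylide by an acid chloride type electrophile, followed by transylidation with the second equivalent of ylide, is the standard entry to acyl-stabilised phosphoranes.

Step 6
Reactants: 5 3,4-O-[(2S,3S)-2,3-dimethoxybutane-2,3-diyl]-2-O-methyl-D-lyxopyranose; 9 S-ethyl 2-(triphenyl-λ5-phosphanylidene)ethanethioate
Product: 10 S-ethyl (2E,4R)-4-[(2R,3R,5S,6S)-3-(hydroxymethyl)-5,6-dimethoxy-5,6-dimethyl-1,4-dioxan-2-yl]-4-methoxybut-2-enethioate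
Conditions: 9, PhCO2H (cat.), toluene, 80 °C
Reagents that add atoms: none
Why: Wittig olefination of the open-chain aldehyde tautomer of the lactol with the stabilised ylide should give mainly the E-thioenoate and release O5 of the sugar as a primary alcohol, and the neutral medium should keep that alcohol from adding to the acceptor (either alkene geometry would serve in step 8).

Step 7
Reactants: 10 S-ethyl (2E,4R)-4-[(2R,3R,5S,6S)-3-(hydroxymethyl)-5,6-dimethoxy-5,6-dimethyl-1,4-dioxan-2-yl]-4-methoxybut-2-enethioate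
Product: 11 S-ethyl (2E,4R)-4-[(2R,3S,5S,6S)-3-formyl-5,6-dimethoxy-5,6-dimethyl-1,4-dioxan-2-yl]-4-methoxybut-2-enethioate
Conditions: Dess–Martin periodinane, CH2Cl2, 0 °C to rt
Reagents that add atoms: none
Why: Dess–Martin oxidation should convert the primary alcohol into the aldehyde under near-neutral conditions that spare thioester, alkene and acetal, the formyl group staying in its stable equatorial position on the dioxane chair.

Step 8
Reactants: 11 S-ethyl (2E,4R)-4-[(2R,3S,5S,6S)-3-formyl-5,6-dimethoxy-5,6-dimethyl-1,4-dioxan-2-yl]-4-methoxybut-2-enethioate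
Product: 14 S-ethyl (2S,3S,4aR,5R,8R,8aR)-5-hydroxy-2,3,8-trimethoxy-2,3-dimethyl-2,3,4a,5,8,8a-hexahydrobenzo[b][1,4]dioxine-6-carbothioate, via phosphonium enolate 12 (not isolated), via phosphonium aldolate 13 (not isolated)
Conditions: PMe3 (0.3 equiv), CH2Cl2 (0.02 M), rt
Reagents that add atoms: none
Why: Trimethylphosphine adds reversibly to C2 of the thioenoate to give the phosphonium enolate 12, C3 of which attacks the formyl carbon C4 to give aldolate 13, and proton transfer from C3 to the alkoxide followed by E1cB loss of the phosphine restores the C2=C3 bond and the catalyst. The closest known reaction type is the phosphine-catalysed intramolecular Morita–Baylis–Hillman cyclisation of ω-formyl α,β-unsaturated thioesters with enolisable aldehyde groups to 6-hydroxycyclohex-1-enecarbothioates. The cyclohexene closes by a 6-(enolexo)-exo-trig aldol addition, and since C5 and C6 hold the two reacting arms as neighbouring equatorial substituents of the rigid dioxane chair, the new ring grows as the second chair of a trans-decalin-like bicycle. C4 is the only lasting new stereocentre and is controlled by that chair: the developing C4–O bond should be axial, because an equatorial oxygen would collide with the planar C3=C7(O−)SEt enolate (A1,3 strain) whereas an axial one lies 1,3-syn to an axial phosphonium group at C2, and axial on this chair means cis to O5, the required configuration. The same epimer should also be favoured at equilibrium, since a pseudoaxial C4–OH avoids A1,2 strain with the acyl group on C3, so reversibility of the aldol step should do no harm. The step needs attack of the phosphine on the acceptor only, without epimerisation, β-elimination or oxa-Michael addition, and this is secured by the activating thioester, by the absence of free hydroxyl groups, by the formyl group already being the stable equatorial epimer and by the dioxane ring holding the C6–O bond out of alignment with the enol π system.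

Step 9
Reactants: 14 S-ethyl (2S,3S,4aR,5R,8R,8aR)-5-hydroxy-2,3,8-trimethoxy-2,3-dimethyl-2,3,4a,5,8,8a-hexahydrobenzo[b][1,4]dioxine-6-carbothioate
Product: 16 (2S,3S,4aR,5R,8R,8aR)-6-(hydroxymethyl)-2,3,8-trimethoxy-2,3-dimethyl-2,3,4a,5,8,8a-hexahydrobenzo[b][1,4]dioxin-5-ol, via enal 15 (not isolated)
Conditions: DIBAL-H (excess), CH2Cl2, −78 to −20 °C; aq. Rochelle salt
Reagents that add atoms: none
Why: 1,2-Reduction of the unsaturated thioester by DIBAL-H should pass through the enal and end at the primary allylic alcohol, the acetal and the methyl ether being inert at low temperature.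

Step 10
Reactants: 16 (2S,3S,4aR,5R,8R,8aR)-6-(hydroxymethyl)-2,3,8-trimethoxy-2,3-dimethyl-2,3,4a,5,8,8a-hexahydrobenzo[b][1,4]dioxin-5-ol
Product: 17 [(2S,3S,4aR,5R,8R,8aR)-5-hydroxy-2,3,8-trimethoxy-2,3-dimethyl-2,3,4a,5,8,8a-hexahydrobenzo[b][1,4]dioxin-6-yl]methyl benzoate
Conditions: BzCl (1.05 equiv), pyridine, CH2Cl2, −40 to 0 °C
Reagents that add atoms: benzoyl chloride O=C(Cl)c1ccccc1
Why: Kinetically selective O-acylation should occur at the unhindered primary allylic alcohol, which reacts much faster than the pseudoaxial secondary C4–OH flanked by the acetal and the trisubstituted alkene.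

Step 11
Reactants: 17 [(2S,3S,4aR,5R,8R,8aR)-5-hydroxy-2,3,8-trimethoxy-2,3-dimethyl-2,3,4a,5,8,8a-hexahydrobenzo[b][1,4]dioxin-6-yl]methyl benzoate
Product: 18 [(3R,4S,5R,6R)-4,5,6-trihydroxy-3-methoxycyclohex-1-en-1-yl]methyl benzoate
Conditions: TFA–H2O (9:1), CH2Cl2, 0 °C to rt
Reagents that add atoms: none
Why: Acid hydrolysis of the butane-2,3-diacetal should release the C5 and C6 hydroxyls, while the benzoate, the methyl ether and the oxygen-deactivated allylic positions should survive the short exposure.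

Step 12
Reactants: 18 [(3R,4S,5R,6R)-4,5,6-trihydroxy-3-methoxycyclohex-1-en-1-yl]methyl benzoate
Product: 20 [(3R,4R,5R,6R)-5-(benzoyloxy)-4,6-dihydroxy-3-methoxycyclohex-1-en-1-yl]methyl benzoate (target), via diphenylborinate 19 (not isolated)
Conditions: BzCl (1.2 equiv), 2-aminoethyl diphenylborinate (10 mol %), i-Pr2NEt, MeCN, rt
Reagents that add atoms: benzoyl chloride O=C(Cl)c1ccccc1
Why: In this borinic-acid-catalysed regioselective acylation the catalyst should bind the only cis-1,2-diol (C4–OH/C5–OH) as the tetracoordinate borinate 19 and pass the benzoyl group to its equatorial oxygen O5, leaving the pseudoaxial allylic C4–OH and the unactivated C6–OH free, as in the 3-O-selective acylation of manno-configured pyranosides.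

**Compound list**

1 | D-lyxose | OC1OC[C@@H](O)[C@H](O)[C@@H]1O | starting material
2 | benzyl α-D-lyxopyranoside | c1ccccc1CO[C@H]2OC[C@@H](O)[C@H](O)[C@@H]2O | intermediate
3 | benzyl 3,4-O-[(2S,3S)-2,3-dimethoxybutane-2,3-diyl]-α-D-lyxopyranoside | c1ccccc1CO[C@H]2OC[C@H]3O[C@](C)(OC)[C@@](C)(OC)O[C@@H]3[C@@H]2O | intermediate
4 | benzyl 3,4-O-[(2S,3S)-2,3-dimethoxybutane-2,3-diyl]-2-O-methyl-α-D-lyxopyranoside | c1ccccc1CO[C@H]2OC[C@H]3O[C@](C)(OC)[C@@](C)(OC)O[C@@H]3[C@@H]2OC | intermediate
5 | 3,4-O-[(2S,3S)-2,3-dimethoxybutane-2,3-diyl]-2-O-methyl-D-lyxopyranose | OC1OC[C@H]2O[C@](C)(OC)[C@@](C)(OC)O[C@@H]2[C@@H]1OC | intermediate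
6 | methyltriphenylphosphonium bromide | C[P+](c1ccccc1)(c1ccccc1)c1ccccc1.[Br-] | starting material
7 | S-ethyl carbonochloridothioate | CCSC(=O)Cl | starting material
8 | methylenetriphenylphosphorane | C=P(c1ccccc1)(c1ccccc1)c1ccccc1 | intermediate
9 | S-ethyl 2-(triphenyl-λ5-phosphanylidene)ethanethioate | CCSC(=O)C=P(c1ccccc1)(c1ccccc1)c1ccccc1 | intermediate
10 | S-ethyl (2E,4R)-4-[(2R,3R,5S,6S)-3-(hydroxymethyl)-5,6-dimethoxy-5,6-dimethyl-1,4-dioxan-2-yl]-4-methoxybut-2-enethioate | CCSC(=O)/C=C/[C@@H](OC)[C@H]1O[C@](C)(OC)[C@@](C)(OC)O[C@@H]1CO | intermediate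
11 | S-ethyl (2E,4R)-4-[(2R,3S,5S,6S)-3-formyl-5,6-dimethoxy-5,6-dimethyl-1,4-dioxan-2-yl]-4-methoxybut-2-enethioate | CCSC(=O)/C=C/[C@@H](OC)[C@H]1O[C@](C)(OC)[C@@](C)(OC)O[C@@H]1C=O | intermediate
12 | phosphonium enolate (PMe3 adduct at C2 of 11) | CCSC([O-])=CC([P+](C)(C)C)[C@@H](OC)[C@H]1O[C@](C)(OC)[C@@](C)(OC)O[C@@H]1C=O | intermediate
13 | phosphonium aldolate (cyclised, C3–C4 bond formed) | CO[C@@H]1C([P+](C)(C)C)C(C(=O)SCC)[C@@H]([O-])[C@H]2O[C@](C)(OC)[C@@](C)(OC)O[C@H]12 | intermediate
14 | S-ethyl (2S,3S,4aR,5R,8R,8aR)-5-hydroxy-2,3,8-trimethoxy-2,3-dimethyl-2,3,4a,5,8,8a-hexahydrobenzo[b][1,4]dioxine-6-carbothioate | CO[C@@H]1C=C(C(=O)SCC)[C@@H](O)[C@H]2O[C@](C)(OC)[C@@](C)(OC)O[C@H]12 | intermediate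
15 | (2S,3S,4aR,5R,8R,8aR)-5-hydroxy-2,3,8-trimethoxy-2,3-dimethyl-2,3,4a,5,8,8a-hexahydrobenzo[b][1,4]dioxine-6-carbaldehyde | CO[C@@H]1C=C(C=O)[C@@H](O)[C@H]2O[C@](C)(OC)[C@@](C)(OC)O[C@H]12 | intermediate
16 | (2S,3S,4aR,5R,8R,8aR)-6-(hydroxymethyl)-2,3,8-trimethoxy-2,3-dimethyl-2,3,4a,5,8,8a-hexahydrobenzo[b][1,4]dioxin-5-ol | CO[C@@H]1C=C(CO)[C@@H](O)[C@H]2O[C@](C)(OC)[C@@](C)(OC)O[C@H]12 | intermediate
17 | [(2S,3S,4aR,5R,8R,8aR)-5-hydroxy-2,3,8-trimethoxy-2,3-dimethyl-2,3,4a,5,8,8a-hexahydrobenzo[b][1,4]dioxin-6-yl]methyl benzoate | CO[C@@H]1C=C(COC(=O)c3ccccc3)[C@@H](O)[C@H]2O[C@](C)(OC)[C@@](C)(OC)O[C@H]12 | intermediate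
18 | [(3R,4S,5R,6R)-4,5,6-trihydroxy-3-methoxycyclohex-1-en-1-yl]methyl benzoate | CO[C@@H]1C=C(COC(=O)c2ccccc2)[C@@H](O)[C@@H](O)[C@@H]1O | intermediate
19 | diphenylborinate of the C4/C5 cis-diol of 18 (diisopropylethylammonium salt) | CO[C@@H]1C=C(COC(=O)c2ccccc2)[C@H]3O[B-](c2ccccc2)(c2ccccc2)O[C@H]3[C@@H]1O.CC[NH+](C(C)C)C(C)C | intermediate
20 | [(3R,4R,5R,6R)-5-(benzoyloxy)-4,6-dihydroxy-3-methoxycyclohex-1-en-1-yl]methyl benzoate | CO[C@@H]1C=C(COC(=O)c2ccccc2)[C@@H](O)[C@@H](OC(=O)c2ccccc2)[C@@H]1O | target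

**Step count**

Total step count: 12. Longest linear sequence: 11 steps (steps 1–4 and 6–12). Step 5 is a one-step side branch.

**Steps most likely to fail**

Step 8. What may go wrong: slow addition of the phosphine to the hindered, γ,δ-dioxygenated acceptor, loss of methoxide from the phosphonium intermediate, or poor facial selectivity at C4.
- The fallback sets out from lactol 5 and comes back at diol 16. It closes the same C3–C4 bond irreversibly from a vinylmetal instead of a catalytic enolate.
- Methyl (triphenylphosphoranylidene)acetate and N-iodosuccinimide give the iodo ylide F1. Wittig reaction of F1 with 5 should give the (Z)-2-iodoenoate alcohol F2.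
- Dess–Martin oxidation gives the iodoenoate aldehyde F3.
- An intramolecular Nozaki–Hiyama–Kishi reaction (CrCl2, cat. NiCl2, DMF) should give the methyl ester carbocycle F4. DIBAL-H then reduces F4 to 16.

Step 12. What may go wrong: competing acylation at O6 or O4, and benzoyl migration in the basic medium.
- The fallback sets out from triol 18 and comes back at target 20. It replaces catalyst control by a protecting-group detour.
- 2,2-Dimethoxypropane with PPTS should take up only the cis C4/C5 diol to give the acetonide F5.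
- TBSOTf and 2,6-lutidine silylate the remaining C6–OH to give the silyl ether F6. Aqueous acetic acid removes the acetonide to give the C4,C5-diol F7.
- BzCl in pyridine at low temperature should acylate the equatorial C5–OH in preference to the pseudoaxial allylic C4–OH to give the dibenzoate silyl ether F8. HF·pyridine then gives 20.

Step 6. What may go wrong: addition of the liberated primary hydroxyl to the new acceptor (oxa-Michael ring closure), and epimerisation next to the aldehyde carbon.
- The fallback sets out from lactol 5 and comes back at aldehyde 11. It introduces the acceptor only after the alcohol has been oxidised.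
- Methylenation of 5 with ylide 8 gives the terminal alkene alcohol F9. Dess–Martin oxidation gives the alkenal F10.
- S-ethyl thioacrylate F11 is made from ylide 9 and paraformaldehyde. Cross-metathesis of F10 with F11 (second-generation Hoveyda–Grubbs catalyst, CH2Cl2, reflux) should give 11.

**Further compounds**

F1 | step 8 | methyl 2-iodo-2-(triphenyl-λ5-phosphanylidene)acetate | COC(=O)C(I)=P(c1ccccc1)(c1ccccc1)c1ccccc1
F2 | step 8 | methyl (2Z,4R)-4-[(2R,3R,5S,6S)-3-(hydroxymethyl)-5,6-dimethoxy-5,6-dimethyl-1,4-dioxan-2-yl]-2-iodo-4-methoxybut-2-enoate | COC(=O)/C(I)=C/[C@@H](OC)[C@H]1O[C@](C)(OC)[C@@](C)(OC)O[C@@H]1CO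
F3 | step 8 | methyl (2Z,4R)-4-[(2R,3S,5S,6S)-3-formyl-5,6-dimethoxy-5,6-dimethyl-1,4-dioxan-2-yl]-2-iodo-4-methoxybut-2-enoate | COC(=O)/C(I)=C/[C@@H](OC)[C@H]1O[C@](C)(OC)[C@@](C)(OC)O[C@@H]1C=O
F4 | step 8 | methyl (2S,3S,4aR,5R,8R,8aR)-5-hydroxy-2,3,8-trimethoxy-2,3-dimethyl-2,3,4a,5,8,8a-hexahydrobenzo[b][1,4]dioxine-6-carboxylate | CO[C@@H]1C=C(C(=O)OC)[C@@H](O)[C@H]2O[C@](C)(OC)[C@@](C)(OC)O[C@H]12
F5 | step 12 | C4,C5-O-isopropylidene derivative of 18 | CO[C@@H]1C=C(COC(=O)c2ccccc2)[C@H]3OC(C)(C)O[C@H]3[C@@H]1O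
F6 | step 12 | C6-O-tert-butyldimethylsilyl ether of F5 | CO[C@@H]1C=C(COC(=O)c2ccccc2)[C@H]3OC(C)(C)O[C@H]3[C@@H]1O[Si](C)(C)C(C)(C)C
F7 | step 12 | C6-O-tert-butyldimethylsilyl ether of 18 (C4,C5-diol) | CO[C@@H]1C=C(COC(=O)c2ccccc2)[C@@H](O)[C@@H](O)[C@@H]1O[Si](C)(C)C(C)(C)C
F8 | step 12 | C6-O-tert-butyldimethylsilyl ether of 20 | CO[C@@H]1C=C(COC(=O)c2ccccc2)[C@@H](O)[C@@H](OC(=O)c2ccccc2)[C@@H]1O[Si](C)(C)C(C)(C)C
F9 | step 6 | terminal alkene alcohol (10 with CH=CH2 in place of the thioenoate) | C=C[C@@H](OC)[C@H]1O[C@](C)(OC)[C@@](C)(OC)O[C@@H]1CO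
F10 | step 6 | terminal alkene aldehyde (11 with CH=CH2 in place of the thioenoate) | C=C[C@@H](OC)[C@H]1O[C@](C)(OC)[C@@](C)(OC)O[C@@H]1C=O
F11 | step 6 | S-ethyl prop-2-enethioate | C=CC(=O)SCC
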